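The route rests on disconnecting the C1–C2 bond of the 7-oxabicyclo[2.2.1]heptane. A rhodium carbenoid at C2 inserts into the tertiary, O7-activated C1–H bond of a trans-2,5-disubstituted 2-methyloxolane. In one operation this closes the cyclohexane ring C1–C6 and the second oxolane O7–C1–C2–C3–C4 and sets C1 and C2. The precursor is an α-diazo methyl ester whose carbenoid carbon sits on quaternary C3 (methyl, 2-chloroethyl, oxolan-2-yl); the chloroethyl arm is an inert stub for chain B. C3 and C4 come from a catalytic asymmetric allylboration, C1 from (S)-hex-5-en-2-ol. Both side chains are grown afterwards and the bromochloride is installed last.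

Key step: step 12

Locants: C1–C6 and O7 are those of the 7-oxabicyclo[2.2.1]heptane core of the target (C1 methyl-bearing bridgehead, C2 carrying chain A, C3 quaternary carrying chain B, C4 bridgehead CH); the same labels are used for the corresponding atoms of all intermediates.
Assumption: (R)-TRIP [(R)-3,3′-bis(2,4,6-triisopropylphenyl)-1,1′-binaphthyl-2,2′-diyl hydrogen phosphate] transfers the allyl group to the Re face of aldehyde 9, the sense it shows with simple aldehydes; if the opposite sense were found, its enantiomer would be used.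
Assumption: compounds 1, 6 and 24 and all unnumbered reagents are purchased.

Step 1
Reactants: 1 tert-butyl(but-3-yn-1-yloxy)dimethylsilane
Product: 3 tert-butyl{[(3E)-4-iodo-3-methylbut-3-en-1-yl]oxy}dimethylsilane, via alkenylalane 2 (not isolated)
Conditions: Me3Al, Cp2ZrCl2 (cat.), CH2Cl2, 0 °C → rt; then I2, THF, −30 °C
Reagents that add atoms: trimethylaluminium C[Al](C)C; iodine [I][I]
Why: Zirconium-catalysed Negishi carboalumination adds methyl and aluminium syn across the terminal alkyne with aluminium on the terminal carbon, and iodinolysis of the carbon–aluminium bond with retention should give the (E)-iodide.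

Step 2
Reactants: 3 tert-butyl{[(3E)-4-iodo-3-methylbut-3-en-1-yl]oxy}dimethylsilane
Product: 5 tert-butyldimethyl{[(3E)-3-methyl-5-(4,4,5,5-tetramethyl-1,3,2-dioxaborolan-2-yl)pent-3-en-1-yl]oxy}silane, via alkenyllithium 4 (not isolated)
Conditions: t-BuLi (2.1 equiv), Et2O, −78 °C; then ClCH2B(pin), −78 °C → rt
Reagents that add atoms: 2-(chloromethyl)-4,4,5,5-tetramethyl-1,3,2-dioxaborolane ClCB1OC(C)(C)C(C)(C)O1
Why: Iodine–lithium exchange keeps the alkene geometry, and the alkenyllithium adds to boron to give an ate complex whose 1,2-metallate shift expels chloride, so the (E)-γ,γ-disubstituted allylboronate should form without allylic transposition.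

Step 3
Reactants: 6 (2S)-hex-5-en-2-ol
Product: 7 (2S)-hex-5-en-2-yl 4-methylbenzenesulfonate
Conditions: TsCl, pyridine, CH2Cl2, 0 °C → rt
Reagents that add atoms: 4-methylbenzenesulfonyl chloride Cc1ccc(cc1)S(=O)(=O)Cl
Why: Sulfonylation takes place at oxygen, so the carbon–oxygen bond and the (S) configuration are untouched and the leaving group for the later ring closure is in place.

Step 4
Reactants: 7 (2S)-hex-5-en-2-yl 4-methylbenzenesulfonate
Product: 9 (2S)-5-oxopentan-2-yl 4-methylbenzenesulfonate, via ozonide 8 (not isolated)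
Conditions: O3, CH2Cl2, −78 °C; then PPh3, −78 °C → rt
Reagents that add atoms: ozone [O-][O+]=O
Why: Ozonolysis with reductive work-up cleaves the only alkene, and the neutral conditions should leave the secondary tosylate intact.

Step 5
Reactants: 9 (2S)-5-oxopentan-2-yl 4-methylbenzenesulfonate; 5 tert-butyldimethyl{[(3E)-3-methyl-5-(4,4,5,5-tetramethyl-1,3,2-dioxaborolan-2-yl)pent-3-en-1-yl]oxy}silane
Product: 10 (2S,5S,6R)-6-(2-{[tert-butyl(dimethyl)silyl]oxy}ethyl)-5-hydroxy-6-methyloct-7-en-2-yl 4-methylbenzenesulfonate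
Conditions: (R)-TRIP (5 mol%), MS 4 Å, toluene, −30 °C → 0 °C; aqueous work-up
Reagents that add atoms: none
Why: Chiral phosphoric acid-catalysed allylboration runs through a closed chair transition state in which the (E)-boronate places the silyloxyethyl arm anti and the methyl group syn to the new hydroxyl (zigzag through C5–C4–C3–vinyl), which fixes quaternary C3 relative to C4, while (R)-TRIP is expected to direct attack to the Re face of the aldehyde and so set (S)-C4.

Step 6
Reactants: 10 (2S,5S,6R)-6-(2-{[tert-butyl(dimethyl)silyl]oxy}ethyl)-5-hydroxy-6-methyloct-7-en-2-yl 4-methylbenzenesulfonate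
Product: 11 tert-butyldimethyl{[(3R)-3-methyl-3-[(2S,5R)-5-methyloxolan-2-yl]pent-4-en-1-yl]oxy}silane
Conditions: NaH, THF, 0 °C → rt
Reagents that add atoms: none
Why: Intramolecular Williamson etherification (5-exo-tet) of the C4 alkoxide on the secondary tosylate inverts C1 from (S) to (R) and, with C4 already set, should give the trans-2,5-disubstituted oxolane in which C1–H is cis to the C3 branch.

Step 7
Reactants: 11 tert-butyldimethyl{[(3R)-3-methyl-3-[(2S,5R)-5-methyloxolan-2-yl]pent-4-en-1-yl]oxy}silane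
Product: 13 (3S)-5-{[tert-butyl(dimethyl)silyl]oxy}-3-methyl-3-[(2S,5R)-5-methyloxolan-2-yl]pentan-1-ol, via alkylborane 12 (not isolated)
Conditions: 9-BBN, THF, 0 °C → rt; then NaOH, H2O2, 0 °C
Reagents that add atoms: hydrogen peroxide OO
Why: Anti-Markovnikov hydroboration of the only alkene with the bulky borane and oxidation of the carbon–boron bond should give the primary alcohol without creating a stereocentre.

Step 8
Reactants: 13 (3S)-5-{[tert-butyl(dimethyl)silyl]oxy}-3-methyl-3-[(2S,5R)-5-methyloxolan-2-yl]pentan-1-ol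
Product: 14 tert-butyl{[(3R)-5-chloro-3-methyl-3-[(2S,5R)-5-methyloxolan-2-yl]pentyl]oxy}dimethylsilane
Conditions: PPh3, N-chlorosuccinimide, CH2Cl2, 0 °C → rt
Reagents that add atoms: N-chlorosuccinimide O=C1CCC(=O)N1Cl
Why: Appel-type chlorination converts the primary alcohol into the chloride under neutral conditions that the silyl ether and the oxolane tolerate.

Step 9
Reactants: 14 tert-butyl{[(3R)-5-chloro-3-methyl-3-[(2S,5R)-5-methyloxolan-2-yl]pentyl]oxy}dimethylsilane
Product: 15 (3R)-5-chloro-3-methyl-3-[(2S,5R)-5-methyloxolan-2-yl]pentanoic acid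
Conditions: CrO3, H2SO4, H2O, acetone, 0 °C → rt
Reagents that add atoms: water O
Why: Aqueous chromic acid cleaves the primary silyl ether and oxidises the liberated alcohol through the aldehyde hydrate to the acid (Jones oxidation), while the alkyl chloride and the ether should survive.

Step 10
Reactants: 15 (3R)-5-chloro-3-methyl-3-[(2S,5R)-5-methyloxolan-2-yl]pentanoic acid
Product: 16 methyl (3R)-5-chloro-3-methyl-3-[(2S,5R)-5-methyloxolan-2-yl]pentanoate
Conditions: Me3SiCHN2, MeOH–toluene, 0 °C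
Reagents that add atoms: (trimethylsilyl)diazomethane C[Si](C)(C)C=[N+]=[N-]
Why: O-Methylation with the diazomethane surrogate is fast and essentially neutral, so the carboxylate has no opportunity to displace the chloride and form a δ-lactone.

Step 11
Reactants: 16 methyl (3R)-5-chloro-3-methyl-3-[(2S,5R)-5-methyloxolan-2-yl]pentanoate
Product: 18 methyl (3S)-5-chloro-2-diazo-3-methyl-3-[(2S,5R)-5-methyloxolan-2-yl]pentanoate, via trifluoroacetyl ester 17 (not isolated)
Conditions: LiN(i-Pr)2, THF, −78 °C; CF3CO2CH2CF3; then 4-acetamidobenzenesulfonyl azide, Et3N, H2O, MeCN, rt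
Reagents that add atoms: 4-acetamidobenzenesulfonyl azide CC(=O)Nc1ccc(cc1)S(=O)(=O)N=[N+]=[N-]
Why: Enolisation at the only enolisable position, Claisen-type trifluoroacetylation and Regitz deacylative diazo transfer should give the α-diazo ester without touching quaternary C3 or the oxolane stereocentres.

Step 12
Reactants: 18 methyl (3S)-5-chloro-2-diazo-3-methyl-3-[(2S,5R)-5-methyloxolan-2-yl]pentanoate
Product: 19 methyl (1R,2S,3S,4S)-3-(2-chloroethyl)-1,3-dimethyl-7-oxabicyclo[2.2.1]heptane-2-carboxylate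
Conditions: Rh2(OAc)4 (1 mol%), CH2Cl2, 40 °C, slow addition of 18
Reagents that add atoms: none
Why: Rh2(OAc)4 should expel N2 from 18 to give an electrophilic rhodium carbenoid at C2 which, having no β-hydrogen on quaternary C3, engages the tertiary C1–H bond through a three-centre, hydride-transfer-like transition state and forms C1–C2 with retention at C1. The closest known reaction type is the dirhodium-catalysed intramolecular 1,5 C–H insertion of α-diazo esters at C–H bonds activated by an adjacent ether oxygen. The new bond closes the second oxolane ring O7–C1–C2–C3–C4 in the five-membered (1,5) mode and, as a 1,3-transannular bridge across the existing oxolane, thereby also the cyclohexane ring C1–C6. C1 is fixed by retention, which is why the trans-2,5-oxolane (C1–H cis to the C3 branch on C4) is required, and C2 should place the ester exo, on the side of the C3 methyl group and away from the endo chloroethyl arm and the C5–C6 bridge, which is also the thermodynamically preferred position. The step needs site selectivity for C1–H over C6–H (1,5) and C5–H (1,4), secured by O7 activation of C1–H against methylenes deactivated by the β-oxygen, and chemoselectivity over ylide formation, secured by a 2-chloroethyl arm that offers no basic heteroatom, no alkene and only chlorine-deactivated C–H bonds outside 1,5 reach.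

Step 13
Reactants: 19 methyl (1R,2S,3S,4S)-3-(2-chloroethyl)-1,3-dimethyl-7-oxabicyclo[2.2.1]heptane-2-carboxylate
Product: 20 methyl (1R,2S,3S,4S)-3-(2-iodoethyl)-1,3-dimethyl-7-oxabicyclo[2.2.1]heptane-2-carboxylate
Conditions: NaI, butan-2-one, 80 °C
Reagents that add atoms: sodium iodide [Na+].[I-]
Why: Finkelstein exchange at the unhindered primary carbon is driven by precipitation of NaCl and gives the more reactive iodide for the cross-coupling.

Step 14
Reactants: 20 methyl (1R,2S,3S,4S)-3-(2-iodoethyl)-1,3-dimethyl-7-oxabicyclo[2.2.1]heptane-2-carboxylate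
Product: 21 methyl (1R,2S,3S,4S)-1,3-dimethyl-3-(4-methylpent-3-en-1-yl)-7-oxabicyclo[2.2.1]heptane-2-carboxylate
Conditions: (CH3)2C=CHMgBr, Li2CuCl4 (cat.), THF, −20 °C → 0 °C
Reagents that add atoms: (2-methylprop-1-en-1-yl)magnesium bromide CC(C)=C[Mg]Br
Why: Copper-catalysed cross-coupling of the primary alkyl iodide with the alkenyl Grignard reagent is much faster than addition to the methyl ester, which is shielded by the flanking quaternary carbons C1 and C3, so the prenyl-type terminus of chain B should form chemoselectively.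

Step 15
Reactants: 21 methyl (1R,2S,3S,4S)-1,3-dimethyl-3-(4-methylpent-3-en-1-yl)-7-oxabicyclo[2.2.1]heptane-2-carboxylate
Product: 22 (1R,2S,3S,4S)-1,3-dimethyl-3-(4-methylpent-3-en-1-yl)-7-oxabicyclo[2.2.1]heptane-2-carbaldehyde
Conditions: i-Bu2AlH (1.2 equiv), CH2Cl2, −78 °C; then aq. KNaC4H4O6
Reagents that add atoms: none
Why: At −78 °C the hindered ester is reduced only as far as the aluminium hemiacetal, which collapses to the aldehyde on work-up, and these mild conditions should preserve the exo configuration at C2.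

Step 16
Reactants: 22 (1R,2S,3S,4S)-1,3-dimethyl-3-(4-methylpent-3-en-1-yl)-7-oxabicyclo[2.2.1]heptane-2-carbaldehyde
Product: 23 (1R,2S,3S,4S)-2-ethenyl-1,3-dimethyl-3-(4-methylpent-3-en-1-yl)-7-oxabicyclo[2.2.1]heptane
Conditions: Ph3PCH3Br, KN(SiMe3)2, THF, 0 °C; then 22, −78 °C → 0 °C
Reagents that add atoms: methyltriphenylphosphonium bromide C[P+](c1ccccc1)(c1ccccc1)c1ccccc1.[Br-]
Why: Wittig methylenation with the non-stabilised ylide at low temperature is faster than enolisation of the hindered aldehyde, so C2 should not epimerise.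

Step 17
Reactants: 24 but-2-yn-1-ol
Product: 26 (2Z)-3-iodobut-2-en-1-ol, via alkenylalanate 25 (not isolated)
Conditions: NaAlH2(OCH2CH2OCH3)2, THF, 0 °C → rt; then I2, −78 °C
Reagents that add atoms: iodine [I][I]
Why: Hydroxyl-directed trans-hydroalumination places aluminium on C3 in a five-membered alanate, and iodinolysis with retention should give the (Z)-iodide with iodine cis to the hydroxymethyl group.

Step 18
Reactants: 23 (1R,2S,3S,4S)-2-ethenyl-1,3-dimethyl-3-(4-methylpent-3-en-1-yl)-7-oxabicyclo[2.2.1]heptane; 26 (2Z)-3-iodobut-2-en-1-ol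
Product: 28 (2Z)-5-[(1R,2S,3S,4S)-1,3-dimethyl-3-(4-methylpent-3-en-1-yl)-7-oxabicyclo[2.2.1]heptan-2-yl]-3-methylpent-2-en-1-ol, via alkylborane 27 (not isolated)
Conditions: 9-BBN, THF, rt; then 26, Pd(dppf)Cl2 (5 mol%), AsPh3, Cs2CO3, DMF–H2O, rt
Reagents that add atoms: none
Why: 9-BBN hydroborates the monosubstituted alkene in preference to the trisubstituted one, and B-alkyl Suzuki–Miyaura coupling with the alkenyl iodide keeps the alkene geometry, so the (Z)-trisubstituted allylic alcohol should result.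

Step 19
Reactants: 28 (2Z)-5-[(1R,2S,3S,4S)-1,3-dimethyl-3-(4-methylpent-3-en-1-yl)-7-oxabicyclo[2.2.1]heptan-2-yl]-3-methylpent-2-en-1-ol
Product: 29 [(2R,3S)-3-{2-[(1R,2S,3S,4S)-1,3-dimethyl-3-(4-methylpent-3-en-1-yl)-7-oxabicyclo[2.2.1]heptan-2-yl]ethyl}-3-methyloxiran-2-yl]methanol
Conditions: Ti(OiPr)4 (cat.), D-(−)-diethyl tartrate (cat.), t-BuOOH, MS 4 Å, CH2Cl2, −20 °C
Reagents that add atoms: tert-butyl hydroperoxide CC(C)(C)OO
Why: Sharpless asymmetric epoxidation acts only on the allylic alcohol and, with D-(−)-diethyl tartrate on the (Z)-alkene, should deliver oxygen to the face that gives the (2R,3S)-epoxy alcohol, which sets the future carbinol carbon of chain A as (S).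

Step 20
Reactants: 29 [(2R,3S)-3-{2-[(1R,2S,3S,4S)-1,3-dimethyl-3-(4-methylpent-3-en-1-yl)-7-oxabicyclo[2.2.1]heptan-2-yl]ethyl}-3-methyloxiran-2-yl]methanol
Product: 30 (1R,2S,3S,4S)-2-{2-[(2S,3S)-3-(iodomethyl)-2-methyloxiran-2-yl]ethyl}-1,3-dimethyl-3-(4-methylpent-3-en-1-yl)-7-oxabicyclo[2.2.1]heptane
Conditions: I2, PPh3, imidazole, CH2Cl2, 0 °C
Reagents that add atoms: iodine [I][I]
Why: Appel-type iodination of the primary alcohol under imidazole buffering leaves the acid-sensitive trisubstituted epoxide intact.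

Step 21
Reactants: 30 (1R,2S,3S,4S)-2-{2-[(2S,3S)-3-(iodomethyl)-2-methyloxiran-2-yl]ethyl}-1,3-dimethyl-3-(4-methylpent-3-en-1-yl)-7-oxabicyclo[2.2.1]heptane
Product: 31 (3S)-5-[(1R,2S,3S,4S)-1,3-dimethyl-3-(4-methylpent-3-en-1-yl)-7-oxabicyclo[2.2.1]heptan-2-yl]-3-methylpent-1-en-3-ol
Conditions: Zn, EtOH, 80 °C
Reagents that add atoms: none
Why: Zinc inserts into the carbon–iodine bond and the organozinc undergoes β-elimination with opening of the epoxide (reductive 1,3-transposition), so the carbon–oxygen bond at the tertiary carbon is never broken and its (S) configuration is carried into the tertiary allylic alcohol.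

Step 22
Reactants: 31 (3S)-5-[(1R,2S,3S,4S)-1,3-dimethyl-3-(4-methylpent-3-en-1-yl)-7-oxabicyclo[2.2.1]heptan-2-yl]-3-methylpent-1-en-3-ol
Product: 32 {[(3S)-5-[(1R,2S,3S,4S)-1,3-dimethyl-3-(4-methylpent-3-en-1-yl)-7-oxabicyclo[2.2.1]heptan-2-yl]-3-methylpent-1-en-3-yl]oxy}triethylsilane
Conditions: Et3SiOTf, 2,6-lutidine, CH2Cl2, −78 °C
Reagents that add atoms: triethylsilyl trifluoromethanesulfonate CC[Si](CC)(CC)OS(=O)(=O)C(F)(F)F
Why: Silylation with the reactive triflate masks the ionisation-prone tertiary allylic alcohol, so that the only free hydroxyl in step 25 will be that of the bromohydrin.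

Step 23
Reactants: 32 {[(3S)-5-[(1R,2S,3S,4S)-1,3-dimethyl-3-(4-methylpent-3-en-1-yl)-7-oxabicyclo[2.2.1]heptan-2-yl]-3-methylpent-1-en-3-yl]oxy}triethylsilane
Product: 33 {[(3S)-5-{(1R,2S,3S,4S)-3-{2-[(2R)-3,3-dimethyloxiran-2-yl]ethyl}-1,3-dimethyl-7-oxabicyclo[2.2.1]heptan-2-yl}-3-methylpent-1-en-3-yl]oxy}triethylsilane
Conditions: D-fructose-derived ketone catalyst (1,2:4,5-di-O-isopropylidene-D-erythro-hexo-2,3-diulo-2,6-pyranose, 30 mol%), KHSO5, K2CO3, Bu4NHSO4, MeCN–CH2(OMe)2–aq. Na2B4O7, 0 °C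
Reagents that add atoms: potassium peroxymonosulfate [K+].[O-]S(=O)(=O)OO
Why: In the Shi epoxidation the chiral dioxirane attacks only the electron-rich trisubstituted alkene and, by the spiro transition-state model, should give the (R)-epoxide under catalyst control, the remote stereocentres having no influence.

Step 24
Reactants: 33 {[(3S)-5-{(1R,2S,3S,4S)-3-{2-[(2R)-3,3-dimethyloxiran-2-yl]ethyl}-1,3-dimethyl-7-oxabicyclo[2.2.1]heptan-2-yl}-3-methylpent-1-en-3-yl]oxy}triethylsilane
Product: 34 (3S)-3-bromo-5-{(1R,2S,3S,4S)-1,3-dimethyl-2-[(3S)-3-methyl-3-(triethylsilyloxy)pent-4-en-1-yl]-7-oxabicyclo[2.2.1]heptan-3-yl}-2-methylpentan-2-ol (locants of the core as defined above)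
Conditions: Li2NiBr4 (0.4 M in THF), 0 °C → rt
Reagents that add atoms: dilithium tetrabromonickelate [Li+].[Li+].Br[Ni-2](Br)(Br)Br
Why: The soft bromide opens the epoxide in an SN2 fashion at the secondary carbon with inversion, which converts the (R)-epoxide into the (S)-bromide with a tertiary alcohol next to it.

Step 25
Reactants: 34 (3S)-3-bromo-5-{(1R,2S,3S,4S)-1,3-dimethyl-2-[(3S)-3-methyl-3-(triethylsilyloxy)pent-4-en-1-yl]-7-oxabicyclo[2.2.1]heptan-3-yl}-2-methylpentan-2-ol
Product: 35 {[(3S)-5-{(1R,2S,3S,4S)-3-[(3S)-3-bromo-4-chloro-4-methylpentyl]-1,3-dimethyl-7-oxabicyclo[2.2.1]heptan-2-yl}-3-methylpent-1-en-3-yl]oxy}triethylsilane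
Conditions: 1-chloro-N,N,2-trimethylprop-1-en-1-amine, CH2Cl2, 0 °C → rt
Reagents that add atoms: 1-chloro-N,N,2-trimethylprop-1-en-1-amine CC(C)=C(Cl)N(C)C
Why: The α-chloroenamine activates the tertiary hydroxyl under neutral conditions, ionisation is assisted by the neighbouring bromine, and chloride opens the bromonium ion at the tertiary carbon (deoxychlorination with anchimeric assistance), so the carbon–bromine stereocentre should be retained.

Step 26
Reactants: 35 {[(3S)-5-{(1R,2S,3S,4S)-3-[(3S)-3-bromo-4-chloro-4-methylpentyl]-1,3-dimethyl-7-oxabicyclo[2.2.1]heptan-2-yl}-3-methylpent-1-en-3-yl]oxy}triethylsilane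
Product: 36 (1R,2S,3S,4S)-3-[(3S)-3-bromo-4-chloro-4-methylpentyl]-2-[(3S)-3-hydroxy-3-methylpent-4-en-1-yl]-1,3-dimethyl-7-oxabicyclo[2.2.1]heptane
Conditions: HF·pyridine, pyridine, THF, 0 °C → rt
Reagents that add atoms: none
Why: Buffered fluoride-mediated desilylation removes the triethylsilyl group without a base that could eliminate the vicinal bromochloride and without acid strong enough to ionise the tertiary allylic alcohol, and should give the target.

Compound list
1 | tert-butyl(but-3-yn-1-yloxy)dimethylsilane | C#CCCO[Si](C)(C)C(C)(C)C | starting material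
2 | [(1E)-4-{[tert-butyl(dimethyl)silyl]oxy}-2-methylbut-1-en-1-yl]dimethylalane | C[Al](C)/C=C(\C)CCO[Si](C)(C)C(C)(C)C | intermediate
3 | tert-butyl{[(3E)-4-iodo-3-methylbut-3-en-1-yl]oxy}dimethylsilane | I/C=C(\C)CCO[Si](C)(C)C(C)(C)C | intermediate
4 | [(1E)-4-{[tert-butyl(dimethyl)silyl]oxy}-2-methylbut-1-en-1-yl]lithium | [Li]/C=C(\C)CCO[Si](C)(C)C(C)(C)C | intermediate
5 | tert-butyldimethyl{[(3E)-3-methyl-5-(4,4,5,5-tetramethyl-1,3,2-dioxaborolan-2-yl)pent-3-en-1-yl]oxy}silane | CC1(C)OB(C/C=C(\C)CCO[Si](C)(C)C(C)(C)C)OC1(C)C | intermediate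
6 | (2S)-hex-5-en-2-ol | C=CCC[C@H](C)O | starting material
7 | (2S)-hex-5-en-2-yl 4-methylbenzenesulfonate | C=CCC[C@H](C)OS(=O)(=O)c1ccc(C)cc1 | intermediate
8 | (2S)-4-(1,2,4-trioxolan-3-yl)butan-2-yl 4-methylbenzenesulfonate | C1OOC(CC[C@H](C)OS(=O)(=O)c2ccc(C)cc2)O1 | intermediate
9 | (2S)-5-oxopentan-2-yl 4-methylbenzenesulfonate | O=CCC[C@H](C)OS(=O)(=O)c1ccc(C)cc1 | intermediate
10 | (2S,5S,6R)-6-(2-{[tert-butyl(dimethyl)silyl]oxy}ethyl)-5-hydroxy-6-methyloct-7-en-2-yl 4-methylbenzenesulfonate | CC(C)(C)[Si](C)(C)OCC[C@](C)(C=C)[C@@H](O)CC[C@H](C)OS(=O)(=O)c1ccc(C)cc1 | intermediate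
11 | tert-butyldimethyl{[(3R)-3-methyl-3-[(2S,5R)-5-methyloxolan-2-yl]pent-4-en-1-yl]oxy}silane | CC(C)(C)[Si](C)(C)OCC[C@](C)(C=C)[C@@H]1CC[C@@H](C)O1 | intermediate
12 | 9-{(3S)-5-{[tert-butyl(dimethyl)silyl]oxy}-3-methyl-3-[(2S,5R)-5-methyloxolan-2-yl]pentyl}-9-borabicyclo[3.3.1]nonane | CC(C)(C)[Si](C)(C)OCC[C@](C)(CCB3C4CCCC3CCC4)[C@@H]1CC[C@@H](C)O1 | intermediate
13 | (3S)-5-{[tert-butyl(dimethyl)silyl]oxy}-3-methyl-3-[(2S,5R)-5-methyloxolan-2-yl]pentan-1-ol | CC(C)(C)[Si](C)(C)OCC[C@](C)(CCO)[C@@H]1CC[C@@H](C)O1 | intermediate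
14 | tert-butyl{[(3R)-5-chloro-3-methyl-3-[(2S,5R)-5-methyloxolan-2-yl]pentyl]oxy}dimethylsilane | CC(C)(C)[Si](C)(C)OCC[C@](C)(CCCl)[C@@H]1CC[C@@H](C)O1 | intermediate
15 | (3R)-5-chloro-3-methyl-3-[(2S,5R)-5-methyloxolan-2-yl]pentanoic acid | OC(=O)C[C@](C)(CCCl)[C@@H]1CC[C@@H](C)O1 | intermediate
16 | methyl (3R)-5-chloro-3-methyl-3-[(2S,5R)-5-methyloxolan-2-yl]pentanoate | COC(=O)C[C@](C)(CCCl)[C@@H]1CC[C@@H](C)O1 | intermediate
17 | methyl (3S)-5-chloro-3-methyl-3-[(2S,5R)-5-methyloxolan-2-yl]-2-(trifluoroacetyl)pentanoate (both C2 epimers) | COC(=O)C(C(=O)C(F)(F)F)[C@](C)(CCCl)[C@@H]1CC[C@@H](C)O1 | intermediate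
18 | methyl (3S)-5-chloro-2-diazo-3-methyl-3-[(2S,5R)-5-methyloxolan-2-yl]pentanoate | COC(=O)C(=[N+]=[N-])[C@](C)(CCCl)[C@@H]1CC[C@@H](C)O1 | intermediate
19 | methyl (1R,2S,3S,4S)-3-(2-chloroethyl)-1,3-dimethyl-7-oxabicyclo[2.2.1]heptane-2-carboxylate | COC(=O)[C@H]1[C@](C)(CCCl)[C@@H]2CC[C@@]1(C)O2 | intermediate
20 | methyl (1R,2S,3S,4S)-3-(2-iodoethyl)-1,3-dimethyl-7-oxabicyclo[2.2.1]heptane-2-carboxylate | COC(=O)[C@H]1[C@](C)(CCI)[C@@H]2CC[C@@]1(C)O2 | intermediate
21 | methyl (1R,2S,3S,4S)-1,3-dimethyl-3-(4-methylpent-3-en-1-yl)-7-oxabicyclo[2.2.1]heptane-2-carboxylate | COC(=O)[C@H]1[C@](C)(CCC=C(C)C)[C@@H]2CC[C@@]1(C)O2 | intermediate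
22 | (1R,2S,3S,4S)-1,3-dimethyl-3-(4-methylpent-3-en-1-yl)-7-oxabicyclo[2.2.1]heptane-2-carbaldehyde | O=C[C@H]1[C@](C)(CCC=C(C)C)[C@@H]2CC[C@@]1(C)O2 | intermediate
23 | (1R,2S,3S,4S)-2-ethenyl-1,3-dimethyl-3-(4-methylpent-3-en-1-yl)-7-oxabicyclo[2.2.1]heptane | C=C[C@H]1[C@](C)(CCC=C(C)C)[C@@H]2CC[C@@]1(C)O2 | intermediate
24 | but-2-yn-1-ol | CC#CCO | starting material
25 | sodium 2,2-bis(2-methoxyethoxy)-3-methyl-2,5-dihydro-1,2-oxaluminol-2-uide | CC1=CCO[Al-]1(OCCOC)OCCOC.[Na+] | intermediate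
26 | (2Z)-3-iodobut-2-en-1-ol | C/C(I)=C/CO | intermediate
27 | 9-{2-[(1R,2S,3S,4S)-1,3-dimethyl-3-(4-methylpent-3-en-1-yl)-7-oxabicyclo[2.2.1]heptan-2-yl]ethyl}-9-borabicyclo[3.3.1]nonane | C(CB3C4CCCC3CCC4)[C@H]1[C@](C)(CCC=C(C)C)[C@@H]2CC[C@@]1(C)O2 | intermediate
28 | (2Z)-5-[(1R,2S,3S,4S)-1,3-dimethyl-3-(4-methylpent-3-en-1-yl)-7-oxabicyclo[2.2.1]heptan-2-yl]-3-methylpent-2-en-1-ol | OC/C=C(C)\CC[C@H]1[C@](C)(CCC=C(C)C)[C@@H]2CC[C@@]1(C)O2 | intermediate
29 | [(2R,3S)-3-{2-[(1R,2S,3S,4S)-1,3-dimethyl-3-(4-methylpent-3-en-1-yl)-7-oxabicyclo[2.2.1]heptan-2-yl]ethyl}-3-methyloxiran-2-yl]methanol | OC[C@H]1O[C@@]1(C)CC[C@H]2[C@](C)(CCC=C(C)C)[C@@H]3CC[C@@]2(C)O3 | intermediate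
30 | (1R,2S,3S,4S)-2-{2-[(2S,3S)-3-(iodomethyl)-2-methyloxiran-2-yl]ethyl}-1,3-dimethyl-3-(4-methylpent-3-en-1-yl)-7-oxabicyclo[2.2.1]heptane | IC[C@H]1O[C@@]1(C)CC[C@H]2[C@](C)(CCC=C(C)C)[C@@H]3CC[C@@]2(C)O3 | intermediate
31 | (3S)-5-[(1R,2S,3S,4S)-1,3-dimethyl-3-(4-methylpent-3-en-1-yl)-7-oxabicyclo[2.2.1]heptan-2-yl]-3-methylpent-1-en-3-ol | C=C[C@@](C)(O)CC[C@H]1[C@](C)(CCC=C(C)C)[C@@H]2CC[C@@]1(C)O2 | intermediate
32 | {[(3S)-5-[(1R,2S,3S,4S)-1,3-dimethyl-3-(4-methylpent-3-en-1-yl)-7-oxabicyclo[2.2.1]heptan-2-yl]-3-methylpent-1-en-3-yl]oxy}triethylsilane | C=C[C@@](C)(O[Si](CC)(CC)CC)CC[C@H]1[C@](C)(CCC=C(C)C)[C@@H]2CC[C@@]1(C)O2 | intermediate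
33 | {[(3S)-5-{(1R,2S,3S,4S)-3-{2-[(2R)-3,3-dimethyloxiran-2-yl]ethyl}-1,3-dimethyl-7-oxabicyclo[2.2.1]heptan-2-yl}-3-methylpent-1-en-3-yl]oxy}triethylsilane | C=C[C@@](C)(O[Si](CC)(CC)CC)CC[C@H]1[C@](C)(CC[C@H]2OC2(C)C)[C@@H]3CC[C@@]1(C)O3 | intermediate
34 | triethylsilyl ether 32 in which chain B is (3S)-3-bromo-4-hydroxy-4-methylpentyl, core (1R,2S,3S,4S), chain A carbinol (S) | C=C[C@@](C)(O[Si](CC)(CC)CC)CC[C@H]1[C@](C)(CC[C@H](Br)C(C)(C)O)[C@@H]2CC[C@@]1(C)O2 | intermediate
35 | {[(3S)-5-{(1R,2S,3S,4S)-3-[(3S)-3-bromo-4-chloro-4-methylpentyl]-1,3-dimethyl-7-oxabicyclo[2.2.1]heptan-2-yl}-3-methylpent-1-en-3-yl]oxy}triethylsilane | C=C[C@@](C)(O[Si](CC)(CC)CC)CC[C@H]1[C@](C)(CC[C@H](Br)C(C)(C)Cl)[C@@H]2CC[C@@]1(C)O2 | intermediate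
36 | (1R,2S,3S,4S)-3-[(3S)-3-bromo-4-chloro-4-methylpentyl]-2-[(3S)-3-hydroxy-3-methylpent-4-en-1-yl]-1,3-dimethyl-7-oxabicyclo[2.2.1]heptane | C=C[C@@](C)(O)CC[C@H]1[C@](C)(CC[C@H](Br)C(C)(C)Cl)[C@@H]2CC[C@@]1(C)O2 | target

Total step count: 26. Longest linear sequence: 23 steps (steps 1–2, 5–16 and 18–26; steps 3–4 and 17 prepare the two side fragments).

Steps most likely to fail

Step 12 (transannular C–H insertion). The carbenoid may be consumed by dimerisation, by insertion at C6–H or by intermolecular ylide formation at O7 before the strained transannular transition state is reached. The fallback makes the same C1–C2 bond by a polar ring closure. Setting out from ester 16, RuCl3 (cat.) and NaIO4 in CCl4–MeCN–H2O should hydroxylate the more accessible tertiary ether C–H at C1 to give the lactol methyl (3R)-5-chloro-3-[(2S)-5-hydroxy-5-methyloxolan-2-yl]-3-methylpentanoate F1. Methanol with pyridinium 4-toluenesulfonate should then give the ketal methyl (3R)-5-chloro-3-[(2S)-5-methoxy-5-methyloxolan-2-yl]-3-methylpentanoate F2. LiN(i-Pr)2 and Me3SiCl at −78 °C should convert the ester into the silyl ketene acetal {[(3S)-5-chloro-1-methoxy-3-[(2S)-5-methoxy-5-methyloxolan-2-yl]-3-methylpent-1-en-1-yl]oxy}trimethylsilane F3. Catalytic Me3SiOTf at −78 °C should ionise the ketal to the 2-methyloxolan-2-ylium ion, which the ketene acetal attacks across the ring (intramolecular Mukaiyama-type addition to a cyclic oxocarbenium ion; the tether allows only the required configuration at C1), and the route is rejoined at 19.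

Step 25 (tertiary chloride next to the bromide). The bromonium or tertiary cation may lose a proton to give an isopropenyl group, or be captured transannularly by O7 instead of by chloride. The fallback sets out from alkene 32 and uses electrophilic bromochlorination with N-bromosuccinimide and Bu4NCl in CH2Cl2 at −78 °C, where chloride opens the bromonium ion at the tertiary carbon. With no controlling element at this remote alkene it should give 35 together with its bromide epimer {[(3S)-5-{(1R,2S,3S,4S)-3-[(3R)-3-bromo-4-chloro-4-methylpentyl]-1,3-dimethyl-7-oxabicyclo[2.2.1]heptan-2-yl}-3-methylpent-1-en-3-yl]oxy}triethylsilane F4, to be separated by preparative HPLC, and the route is rejoined at 35.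

Step 5 (asymmetric allylboration). Facial selectivity at the aldehyde may be poor because the bulky γ,γ-disubstituted boronate fits the catalyst pocket badly; the C3/C4 relationship is not at risk, since the chair transition state sets it. The fallback replaces catalyst control by resolution through the pool-derived C1 stereocentre. Setting out from 9 and 5, the uncatalysed allylboration (toluene, rt) should give 10 together with (2S,5R,6S)-6-(2-{[tert-butyl(dimethyl)silyl]oxy}ethyl)-5-hydroxy-6-methyloct-7-en-2-yl 4-methylbenzenesulfonate F5. NaH closes both, and the trans-oxolane 11 is separated by chromatography from the cis-oxolane tert-butyldimethyl{[(3S)-3-methyl-3-[(2R,5R)-5-methyloxolan-2-yl]pent-4-en-1-yl]oxy}silane F6, so the route is rejoined at 11.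

Further compounds
F1 | step 12 | methyl (3R)-5-chloro-3-[(2S)-5-hydroxy-5-methyloxolan-2-yl]-3-methylpentanoate | COC(=O)C[C@](C)(CCCl)[C@@H]1CCC(C)(O)O1
F2 | step 12 | methyl (3R)-5-chloro-3-[(2S)-5-methoxy-5-methyloxolan-2-yl]-3-methylpentanoate | COC(=O)C[C@](C)(CCCl)[C@@H]1CCC(C)(OC)O1
F3 | step 12 | {[(3S)-5-chloro-1-methoxy-3-[(2S)-5-methoxy-5-methyloxolan-2-yl]-3-methylpent-1-en-1-yl]oxy}trimethylsilane | COC(O[Si](C)(C)C)=C[C@](C)(CCCl)[C@@H]1CCC(C)(OC)O1
F4 | step 25 | {[(3S)-5-{(1R,2S,3S,4S)-3-[(3R)-3-bromo-4-chloro-4-methylpentyl]-1,3-dimethyl-7-oxabicyclo[2.2.1]heptan-2-yl}-3-methylpent-1-en-3-yl]oxy}triethylsilane | C=C[C@@](C)(O[Si](CC)(CC)CC)CC[C@H]1[C@](C)(CC[C@@H](Br)C(C)(C)Cl)[C@@H]2CC[C@@]1(C)O2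
F5 | step 5 | (2S,5R,6S)-6-(2-{[tert-butyl(dimethyl)silyl]oxy}ethyl)-5-hydroxy-6-methyloct-7-en-2-yl 4-methylbenzenesulfonate | CC(C)(C)[Si](C)(C)OCC[C@@](C)(C=C)[C@H](O)CC[C@H](C)OS(=O)(=O)c1ccc(C)cc1
F6 | step 5 | tert-butyldimethyl{[(3S)-3-methyl-3-[(2R,5R)-5-methyloxolan-2-yl]pent-4-en-1-yl]oxy}silane | CC(C)(C)[Si](C)(C)OCC[C@@](C)(C=C)[C@H]1CC[C@@H](C)O1
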